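Numbering used throughout: **1** 3,4,5-trimethoxyphenol; **2** 6-hydroxy-2,3,4-trimethoxybenzaldehyde; **3** (E)-3-(3,4-dimethoxyphenyl)prop-2-enal; **4** catalyst-bound oxa-Michael enamine (not isolated); **5** (R)-2-(3,4-dimethoxyphenyl)-5,6,7-trimethoxy-2H-chromene-3-carbaldehyde; **6** (S)-2-(3,4-dimethoxyphenyl)-5,6,7-trimethoxy-2H-chromene; **7** (2S)-2-(3,4-dimethoxyphenyl)-5,6,7-trimethoxychroman-4-ol; **8** the target, (2S)-2-(3,4-dimethoxyphenyl)-5,6,7-trimethoxychroman-4-one.

## Analysis of the target

Target 8 is a flavanone: a chroman-4-one in which benzene ring A is fused to the dihydropyranone ring C, with a 3,4-dimethoxyphenyl ring B on C2. Ring A carries methoxy groups on C5, C6 and C7 and is unsubstituted only at C8. All five phenolic oxygens are methyl ethers, so no protecting groups are needed. The only stereocentre is C2 (S), which is benzylic to ring B, bonded to the ring oxygen O1 and β to the C4 ketone. This centre is labile: enolisation toward C3 lets O1 leave as a phenoxide (retro-oxa-Michael opening to the chalcone, which recloses without facial bias), and acid can ionise the C2–O1 bond because ring B is electron-rich. The difficulty is therefore not size but one isolated, fragile stereocentre that must be set with absolute control, with no neighbouring centre to relay from, and then kept away from base once the ketone exists. The strategy rests on the fact that O1 and C4 sit on the adjacent ring A carbons C8a and C4a, the oxygen/formyl pattern of a salicylaldehyde, while C2, C3 and ring B are the β carbon, the α carbon and the aryl group of a cinnamaldehyde. The phenol that corresponds to ring A is symmetric and blocked at the para position, so the required salicylaldehyde is one regiochemically unambiguous formylation away.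

## Retrosynthetic reasoning

**8 ⇒ 7.** The C4 carbonyl is taken back to the secondary alcohol 7. No skeletal bond is cut; the gain is in timing. The ketone is what makes C2 labile, so it is introduced in the last step and under non-basic conditions. The C4 configuration of 7 is irrelevant, since both epimers converge on 8.

**7 ⇒ 6.** The C4–O bond and one C3–H bond are removed to give the C3=C4 alkene 6. C4 is benzylic to a ring A that carries oxygen ortho and para to it, so a hydration that runs through a C4 radical places the oxygen there and nowhere else. A hydroboration would put it on C3, which is why it is not used. The forward step must add H to C3 and O to C4 without touching the doubly activated C2–H bond.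

**6 ⇒ 5.** A formyl group is added to C3 in the retrosynthetic sense, so the forward step cuts the C3–CHO bond. This turns the alkene into an α,β-unsaturated aldehyde, the mark of an aldol condensation, and opens ring C to carbonyl chemistry. The price is one carbon that must later be removed by a decarbonylation that keeps the double bond in place and leaves C2 alone.

**5 ⇒ 2 + 3 (key disconnection).** Ring C is opened at O1–C2 and at C3=C4. Both cuts are polar and matched: the phenol oxygen of 2 is a nucleophile for the β carbon of enal 3, and the α carbon of 3, once it is an enamine, is a nucleophile for the formyl carbon of 2. Cutting only one of these bonds would leave an open-chain intermediate whose ring closure still has to be made stereoselective. Cutting both gives two stable aldehydes of similar size, and the forward reaction forms the ring and the only stereocentre in one catalytic operation. The forward step must deliver the phenol oxygen to one face of the β carbon of 3 and then close the aldol before the reversible addition reverts.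

**2 ⇒ 1.** The C4a–CHO bond is cut, an ortho-formylation in the forward direction. Phenol 1 has two equivalent ortho positions and a methoxy group at the para position, so only one formylation product is possible. Enal 3 is bought.

## Alternatives that were turned down

**Alternative 1:** The C3 methylene of 8 is excised, so C2–C3 and C3–C4 are both cut and ring C contracts to the furan ring of the aromatic silyl enol ether A2 (tert-butyl{[2-(3,4-dimethoxyphenyl)-4,5,6-trimethoxy-1-benzofuran-3-yl]oxy}dimethylsilane).
- Forward key step: a zinc carbenoid carrying a chiral ligand would add a methylene group across the furan C2=C3 bond to give the silyloxycyclopropane A1 (cis-fused 6b-[(tert-butyldimethylsilyl)oxy]-1a-(3,4-dimethoxyphenyl)-4,5,6-trimethoxy-1a,6b-dihydro-1H-cyclopropa[b][1]benzofuran). Fluoride would then release the cyclopropanolate, whose fused bond breaks and expands the five-membered ring to 8.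
- For: the C4 ketone appears at the correct oxidation level during the ring expansion. On the end game this alternative is stronger than the chosen route, which needs three steps to remove one carbon and adjust C4.
- Against: the bond to be cyclopropanated is tetrasubstituted, part of an aromatic furan, and flanked by an aryl ring and a bulky silyl ether. It has no hydroxyl or other Lewis basic anchor, which is what enantioselective zinc carbenoid additions rely on.
- Against, more seriously: C2 is quaternary in A1 and becomes the C2–H centre of 8 only when the fused bond breaks. The configuration of 8 then depends on a second, uncontrolled event, the stereochemical course of protonating a benzylic, oxygen-substituted carbanion, under basic fluoride conditions in which 8 itself can ring-open. Cleavage of an external cyclopropane bond would keep the five-membered ring.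
- Comparison: the chosen route creates C2 directly as a C–H stereocentre by a facial addition with a well-understood catalyst model. That is judged worth the longer end game.

**Alternative 2:** Ring A is cut off at both links to ring C, O1–C8a and C4–C4a, and enters as the aryne A5 (3,4,5-trimethoxybenzyne). C2, C3, C4 and ring B come as the silyl-protected acid A4 ((R)-3-[(tert-butyldimethylsilyl)oxy]-3-(3,4-dimethoxyphenyl)propanoic acid).
- Forward key step: fluoride-generated A5 would take the carboxylate oxygen at the aryne carbon remote from the flanking methoxy group, and the aryl anion next to that methoxy group would capture the acyl carbon. This gives the ortho-hydroxyaryl ketone A3 ((R)-3-[(tert-butyldimethylsilyl)oxy]-3-(3,4-dimethoxyphenyl)-1-(6-hydroxy-2,3,4-trimethoxyphenyl)propan-1-one). Ring C would be closed afterwards by desilylation and a Mitsunobu etherification with inversion.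
- For: the stereocentre comes from very dependable asymmetric chemistry (aldol addition or ketone reduction) and is independent of ring formation. The methoxy group beside the triple bond steers the regiochemistry the right way, and C4 arrives as a ketone. On reliability of absolute stereocontrol and on oxidation level it is stronger than the chosen route.
- Against: A3 is a β-silyloxy ketone formed under basic fluoride conditions, and E1cB loss of the silyloxy group leads to the chalcone A6 ((E)-3-(3,4-dimethoxyphenyl)-1-(6-hydroxy-2,3,4-trimethoxyphenyl)prop-2-en-1-one) and erases the stereocentre. Insertion into the acid C–O bond must outrun plain O-arylation of the carboxylate and arylation of the phenoxide product.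
- Against: the ring is still open after the key step, and the closing substitution takes place at a carbinol benzylic to a 3,4-dimethoxyphenyl ring, where ionisation and elimination to A6 compete with inversion. The pentasubstituted silyl aryl triflate behind A5 and the acid A4 each need several steps, so the count is roughly twice that of the chosen route.
- Comparison: the chosen route offers ring C and C2 in a single catalytic step from two simple aldehydes.

**Alternative 3:** The C3=C4 bond of the cyclic silyl enol ether A7 ((S)-tert-butyl{[2-(3,4-dimethoxyphenyl)-5,6,7-trimethoxy-2H-chromen-4-yl]oxy}dimethylsilane) is cut by retro-metathesis, and O1–C2 by an earlier asymmetric allylic etherification. The precursor is the diene A8 ((S)-tert-butyl({1-[6-{[1-(3,4-dimethoxyphenyl)prop-2-en-1-yl]oxy}-2,3,4-trimethoxyphenyl]ethenyl}oxy)dimethylsilane).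
- Forward key step: a ruthenium alkylidene metathesis catalyst would join the 1-(silyloxy)vinyl group on ring A with the vinyl group on C2 and close ring C as A7. Mild hydrolysis of the enol ether would give 8.
- For: ring-closing metathesis to 2H-chromenes is dependable, and A7 is 8 in masked form with the C4 oxygen already in place. Its end game is one mild step and is stronger than that of the chosen route. Branched-selective asymmetric allylic etherification of cinnamyl electrophiles is also well established.
- Against: the C2–O1 bond of A8 is at once allylic, benzylic to a 3,4-dimethoxyphenyl ring and an aryl ether bond. It ionises easily, so the Lewis acidic silylating conditions needed to make the enol ether, or any ruthenium hydride formed during metathesis, can scramble C2 or move the ether to the linear cinnamyl position.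
- Against: the silyloxy-substituted olefin is 1,1-disubstituted, electron-rich and wedged between two ortho substituents, which makes it a slow metathesis partner. The phenol to be allylated is hindered and hydrogen-bonded to its ortho acyl group.
- Comparison: the sequence to A8 followed by metathesis and hydrolysis is longer than five steps and needs two precious-metal catalysts. The chosen route does spend one equivalent of a rhodium complex, which is its weak point on economy, but it builds ring C and C2 in one organocatalytic step from two aldehydes.

Key step: step 2

Remark on the chemistry: the (S) catalyst is assigned from the usual shielding model of diarylprolinol silyl ether iminium ions, in which the nucleophile enters anti to the diphenyl(silyloxy)methyl group. Should the opposite sense be found, the (R) catalyst is used and nothing else changes. C2 has the same spatial arrangement in 4 to 8; the descriptor is R only in 5, where the formyl-bearing C3 outranks ring B.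

## Route

Step 1
Reactants: 1 3,4,5-trimethoxyphenol
Product: 2 6-hydroxy-2,3,4-trimethoxybenzaldehyde
Conditions: MgCl2 (1.5 equiv), Et3N (3.75 equiv), (CH2O)n (6.8 equiv), THF, reflux; 1 M HCl work-up
Reagents that add atoms: paraformaldehyde (as formaldehyde), C=O
Why: Casnati–Skattebøl ortho-formylation: the magnesium phenoxide delivers formaldehyde to the ortho carbon through a chelate, and a second formaldehyde oxidises the resulting benzylic alkoxide by hydride transfer. The two ortho positions of 1 are equivalent and the para position is blocked by OMe, so only 2 can form.

Step 2
Reactants: 2 6-hydroxy-2,3,4-trimethoxybenzaldehyde; 3 (E)-3-(3,4-dimethoxyphenyl)prop-2-enal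
Product: 5 (R)-2-(3,4-dimethoxyphenyl)-5,6,7-trimethoxy-2H-chromene-3-carbaldehyde, via oxa-Michael enamine 4 (not isolated)
Conditions: 3 (1.3 equiv), (S)-2-[diphenyl(trimethylsilyloxy)methyl]pyrrolidine (20 mol %), 2-nitrobenzoic acid (20 mol %), 4 Å MS, PhMe, 0 °C to rt, dark
Reagents that add atoms: none
Why: This is the secondary-amine-catalysed domino oxa-Michael/aldol condensation of a salicylaldehyde with an enal, a known route to 2-substituted 2H-chromene-3-carbaldehydes. The catalyst condenses with 3 to an E-configured, s-trans iminium ion, the phenol oxygen of 2 adds to its β carbon (O1–C2), and enamine 4 results. The enamine carbon then attacks the ortho formyl group (C3–C4) in a 6-exo-trig aldol closure of ring C (enol-exo in the sense of Baldwin's rules), and dehydration with hydrolysis of the iminium ion releases 5 and the catalyst. The new stereocentre C2 is set in the oxa-Michael step: the diphenyl(trimethylsilyloxy)methyl group on the (S)-pyrrolidine covers the Re face of the β carbon, so oxygen arrives on the Si face, the arrangement that reads R in 5 and S in 8. The step needs chemoselectivity between two aldehydes and 1,4- over 1,2-addition; only the enal gives a conjugated iminium ion, and the phenol is held ortho to the acceptor aldehyde so the aldol is intramolecular. The irreversible dehydration drains the reversible oxa-Michael equilibrium. 2-Nitrobenzoic acid speeds iminium formation and turnover, and low temperature with work-up at full conversion should limit loss of enantiopurity through the dienamine of the product.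

Step 3
Reactants: 5 (R)-2-(3,4-dimethoxyphenyl)-5,6,7-trimethoxy-2H-chromene-3-carbaldehyde
Product: 6 (S)-2-(3,4-dimethoxyphenyl)-5,6,7-trimethoxy-2H-chromene
Conditions: RhCl(PPh3)3 (1.1 equiv), degassed PhMe, 100 °C, Ar, dark; isolation on Et3N-washed silica
Reagents that add atoms: none
Why: Tsuji–Wilkinson decarbonylation of an α,β-unsaturated aldehyde: monovalent rhodium inserts into the formyl C–H bond, the acyl ligand extrudes CO, and C–H reductive elimination leaves hydrogen on C3 with the double bond in place. CO stays bound as RhCl(CO)(PPh3)2, hence one equivalent of the complex. C2 takes no part in the mechanism; the lowest workable temperature, exclusion of light and acid-free isolation are chosen to protect it.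

Step 4
Reactants: 6 (S)-2-(3,4-dimethoxyphenyl)-5,6,7-trimethoxy-2H-chromene
Product: 7 (2S)-2-(3,4-dimethoxyphenyl)-5,6,7-trimethoxychroman-4-ol (both C4 epimers)
Conditions: Co(acac)2 (20 mol %), PhSiH3 (2.5 equiv), O2 (1 atm), THF, rt
Reagents that add atoms: dioxygen, O=O
Why: Mukaiyama hydration: a cobalt hydride transfers a hydrogen atom to C3 so that the radical lies on C4, benzylic to the electron-rich ring A; O2 traps it and the silane reduces the peroxide to the alcohol, so oxygen should end up on C4 only. C2 is untouched, and the C4 configuration is immaterial because it is oxidised in step 5.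

Step 5
Reactants: 7 (2S)-2-(3,4-dimethoxyphenyl)-5,6,7-trimethoxychroman-4-ol
Product: 8 (2S)-2-(3,4-dimethoxyphenyl)-5,6,7-trimethoxychroman-4-one, (2S)-5,6,7,3',4'-pentamethoxyflavanone
Conditions: Dess–Martin periodinane (1.3 equiv), pyridine (3 equiv), CH2Cl2, 0 °C to rt
Reagents that add atoms: none
Why: Dess–Martin oxidation of a secondary benzylic alcohol under pyridine-buffered, non-basic conditions; both C4 epimers converge on the ketone, and the C2 centre, which is labile to base by retro-oxa-Michael ring opening, never meets an enolising base.

## Compound list

1 | 3,4,5-trimethoxyphenol | COc1cc(O)cc(OC)c1OC | starting material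
2 | 6-hydroxy-2,3,4-trimethoxybenzaldehyde | O=Cc1c(O)cc(OC)c(OC)c1OC | intermediate
3 | (E)-3-(3,4-dimethoxyphenyl)prop-2-enal | COc1ccc(/C=C/C=O)cc1OC | starting material
4 | (2S)-1-[(1E,3S)-3-(3,4-dimethoxyphenyl)-3-(2-formyl-3,4,5-trimethoxyphenoxy)prop-1-en-1-yl]-2-[diphenyl(trimethylsilyloxy)methyl]pyrrolidine (oxa-Michael enamine, not isolated) | COc1ccc([C@@H](Oc2cc(OC)c(OC)c(OC)c2C=O)/C=C/N2CCC[C@H]2C(O[Si](C)(C)C)(c2ccccc2)c2ccccc2)cc1OC | intermediate
5 | (R)-2-(3,4-dimethoxyphenyl)-5,6,7-trimethoxy-2H-chromene-3-carbaldehyde | COc1ccc([C@@H]2C(C=O)=Cc3c(cc(OC)c(OC)c3OC)O2)cc1OC | intermediate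
6 | (S)-2-(3,4-dimethoxyphenyl)-5,6,7-trimethoxy-2H-chromene | COc1ccc([C@@H]2C=Cc3c(cc(OC)c(OC)c3OC)O2)cc1OC | intermediate
7 | (2S)-2-(3,4-dimethoxyphenyl)-5,6,7-trimethoxychroman-4-ol (both C4 epimers) | COc1ccc([C@@H]2CC(O)c3c(cc(OC)c(OC)c3OC)O2)cc1OC | intermediate
8 | (2S)-2-(3,4-dimethoxyphenyl)-5,6,7-trimethoxychroman-4-one, (2S)-5,6,7,3',4'-pentamethoxyflavanone | COc1ccc([C@@H]2CC(=O)c3c(cc(OC)c(OC)c3OC)O2)cc1OC | target

## Step count and least certain steps

Total: 5 steps. Longest linear sequence: 5 steps (1 → 2 → 5 → 6 → 7 → 8); enal 3 enters in step 2.

**Step 2 (key step).** The formyl group of 2 sits between OH and OMe and receives electron density from three oxygen donors, so the aldol closure may lag behind the oxa-Michael addition. The adduct can then revert, the enal can be consumed by self-condensation, and prolonged contact with the amine can erode the enantiomeric purity through reversible addition and γ-deprotonation of the product iminium ion. Incomplete facial discrimination with an electron-rich β-aryl enal is the second concern. Fallback: setting out from 2 and 3, the base-mediated, non-asymmetric form of the same domino reaction (K2CO3, 1,4-dioxane, 80 °C), which tolerates hindered salicylaldehydes, should give racemic 2-(3,4-dimethoxyphenyl)-5,6,7-trimethoxy-2H-chromene-3-carbaldehyde F1. Preparative HPLC on a polysaccharide chiral stationary phase then separates the enantiomers, and the R enantiomer rejoins the route as 5. Stereocontrol thus moves from catalysis to resolution.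

**Step 3.** At the temperature needed for CO extrusion, the configuration at C2 may be partly lost through 6π-electrocyclic ring opening to the ortho-quinone methide and reclosure, or through rhodium hydride migration of the double bond into the 2,3-position. Decarbonylation of a hindered, electron-rich enal may also stall. Fallback: setting out from 5, hydrogenation of the C3=C4 bond (H2, 1 atm, Pd/C, EtOAc, rt) should give (2S)-2-(3,4-dimethoxyphenyl)-5,6,7-trimethoxychromane-3-carbaldehyde F2 as C3 epimers. This aldehyde has neither a double bond that can migrate nor an electrocyclic pathway, and its decarbonylation with RhCl(PPh3)3 (PhMe, 100 °C) should give (2S)-2-(3,4-dimethoxyphenyl)-5,6,7-trimethoxychromane F3. DDQ in wet CH2Cl2 at 0 °C then abstracts hydride from C4, the benzylic position ortho and para to ring A oxygens, and water captures the cation. The route is rejoined at 7 and step 4 is bypassed.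

**Step 4.** The benzylic radical may be reduced by a second hydrogen atom transfer instead of being trapped by oxygen (net hydrogenation), radical-chain autoxidation may start at the weak C2–H bond, and the electron-rich benzylic alcohol may ionise during isolation. Fallback: setting out from 6, ionic Markovnikov hydration by oxymercuration with Hg(OAc)2 in THF–H2O at 0 °C should place mercury on C3 and hydroxyl on the benzylic C4, giving acetoxy[(2R)-2-(3,4-dimethoxyphenyl)-4-hydroxy-5,6,7-trimethoxychroman-3-yl]mercury F4. Its spatial arrangement at C2 is that of 6; the descriptor changes because mercury raises the rank of C3. NaBH4 in aqueous NaOH removes the mercury, and the route is rejoined at 7.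

## Further compounds

F1 | step 2 | racemic 2-(3,4-dimethoxyphenyl)-5,6,7-trimethoxy-2H-chromene-3-carbaldehyde | COc1ccc(C2C(C=O)=Cc3c(cc(OC)c(OC)c3OC)O2)cc1OC
F2 | step 3 | (2S)-2-(3,4-dimethoxyphenyl)-5,6,7-trimethoxychromane-3-carbaldehyde (C3 epimers) | COc1ccc([C@@H]2C(C=O)Cc3c(cc(OC)c(OC)c3OC)O2)cc1OC
F3 | step 3 | (2S)-2-(3,4-dimethoxyphenyl)-5,6,7-trimethoxychromane | COc1ccc([C@@H]2CCc3c(cc(OC)c(OC)c3OC)O2)cc1OC
F4 | step 4 | acetoxy[(2R)-2-(3,4-dimethoxyphenyl)-4-hydroxy-5,6,7-trimethoxychroman-3-yl]mercury (C3 and C4 not specified) | COc1ccc([C@@H]2C([Hg]OC(C)=O)C(O)c3c(cc(OC)c(OC)c3OC)O2)cc1OC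
A1 | alternative 1 | cis-fused 6b-[(tert-butyldimethylsilyl)oxy]-1a-(3,4-dimethoxyphenyl)-4,5,6-trimethoxy-1a,6b-dihydro-1H-cyclopropa[b][1]benzofuran, enantiomer as in the SMILES | COc1ccc([C@]23C[C@@]2(O[Si](C)(C)C(C)(C)C)c4c(cc(OC)c(OC)c4OC)O3)cc1OC
A2 | alternative 1 | tert-butyl{[2-(3,4-dimethoxyphenyl)-4,5,6-trimethoxy-1-benzofuran-3-yl]oxy}dimethylsilane | COc1ccc(-c2oc3cc(OC)c(OC)c(OC)c3c2O[Si](C)(C)C(C)(C)C)cc1OC
A3 | alternative 2 | (R)-3-[(tert-butyldimethylsilyl)oxy]-3-(3,4-dimethoxyphenyl)-1-(6-hydroxy-2,3,4-trimethoxyphenyl)propan-1-one | COc1ccc([C@H](O[Si](C)(C)C(C)(C)C)CC(=O)c2c(O)cc(OC)c(OC)c2OC)cc1OC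
A4 | alternative 2 | (R)-3-[(tert-butyldimethylsilyl)oxy]-3-(3,4-dimethoxyphenyl)propanoic acid | COc1ccc([C@H](O[Si](C)(C)C(C)(C)C)CC(=O)O)cc1OC
A5 | alternative 2 | 3,4,5-trimethoxybenzyne (1,2-didehydro-3,4,5-trimethoxybenzene) | COC1=C(OC)C(OC)=CC#C1
A6 | alternative 2 | (E)-3-(3,4-dimethoxyphenyl)-1-(6-hydroxy-2,3,4-trimethoxyphenyl)prop-2-en-1-one | COc1ccc(/C=C/C(=O)c2c(O)cc(OC)c(OC)c2OC)cc1OC
A7 | alternative 3 | (S)-tert-butyl{[2-(3,4-dimethoxyphenyl)-5,6,7-trimethoxy-2H-chromen-4-yl]oxy}dimethylsilane | COc1ccc([C@@H]2C=C(O[Si](C)(C)C(C)(C)C)c3c(cc(OC)c(OC)c3OC)O2)cc1OC
A8 | alternative 3 | (S)-tert-butyl({1-[6-{[1-(3,4-dimethoxyphenyl)prop-2-en-1-yl]oxy}-2,3,4-trimethoxyphenyl]ethenyl}oxy)dimethylsilane | COc1ccc([C@H](C=C)Oc2cc(OC)c(OC)c(OC)c2C(=C)O[Si](C)(C)C(C)(C)C)cc1OC
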